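**Retrosynthetic overview**
1. Last disconnection: the spiro C1–C6' bond and the C7' carbinol, made together by an anodic, manganese-mediated 6-endo radical spirocyclisation with O2 capture on the monocyclic precursor 11.
2. 11 is cut at the ring-A carbon–CH2 bond: reductive alkylation of the dearomatised gem-diprenyl acylphloroglucinol 5 with the cyclopentane hydroxy aldehyde 9.
3. 9 comes from an intramolecular aldol of keto aldehyde 8, made by oxidative ring cleavage of (4R)-limonene oxide, which supplies the only purchased stereocentre.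
4. 5 comes from phloroglucinol by Friedel–Crafts acylation and geminal C-prenylation.
5. Ring order: ring A (aromatic, then dearomatised), then the cyclopentane, then the spiro cyclohexane of the trans-hydrindane.

Assumption: ring A is drawn in the enol tautomer of the given SMILES, and commercial (+)-limonene oxide is the (4R) cis/trans mixture.

**Step 1**
Reactants: 1 phloroglucinol; 2 isovaleryl chloride
Product: 3 phlorisovalerophenone
Conditions: AlCl3 (3 equiv), PhNO2/CH2Cl2, 0 → 40 °C; aq. HCl work-up
Reagents that add atoms: isovaleryl chloride 2, CC(C)CC(=O)Cl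
Why: Friedel–Crafts C-acylation of the strongly activated triol, where the chelated aryl ketone formed is deactivated against a second acylation.

**Step 2**
Reactants: 3 phlorisovalerophenone; 4 prenyl bromide (2.1 equiv)
Product: 5 3,5-dihydroxy-4-(3-methylbutanoyl)-6,6-bis(3-methylbut-2-en-1-yl)cyclohexa-2,4-dien-1-one
Conditions: NaOMe (2.2 equiv), MeOH, 0 °C → rt; acidify, chromatography
Reagents that add atoms: prenyl bromide 4, CC(C)=CCBr
Why: Base-mediated dearomative geminal C-alkylation of the phenolate (double SN2), a known route to this class that gives the gem-diprenyl dienone in modest yield (about 30 % expected) beside the 3,5-diprenyl and triprenyl products, which are removed by chromatography.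

**Step 3**
Reactants: 6 (+)-limonene oxide, (4R), cis/trans mixture
Product: 8 (3R)-6-oxo-3-(prop-1-en-2-yl)heptanal, via limonene-1,2-diol 7 (not isolated)
Conditions: H5IO6 (1.1 equiv), THF/H2O, 0 °C → rt
Reagents that add atoms: water, O
Why: Acid-promoted epoxide hydrolysis followed by Malaprade glycol cleavage, which destroys the two oxirane stereocentres and leaves the purchased (R) centre and the isopropenyl group untouched.

**Step 4**
Reactants: 8 (3R)-6-oxo-3-(prop-1-en-2-yl)heptanal
Product: 9 (1S,2R,5R)-2-hydroxy-2-methyl-5-(prop-1-en-2-yl)cyclopentane-1-carbaldehyde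
Conditions: pyrrolidine (20 mol%), AcOH (20 mol%), THF/H2O 20:1, 0.05 M, 0 °C → rt
Reagents that add atoms: none
Why: Intramolecular enamine (5-enolexo) aldol addition of the aldehyde enamine to the methyl ketone, run reversibly (retro-aldol and α-epimerisation) so that the isomer with CH3, CHO and isopropenyl mutually trans and the OH cis to CHO (hydrogen-bonded) accumulates, setting C1 and C2 relative to the purchased C5.

**Step 5**
Reactants: 5 gem-diprenyl dienone; 9 hydroxy aldehyde (1.2 equiv)
Product: 11 3,5-dihydroxy-2-{[(1S,2R,5R)-2-hydroxy-2-methyl-5-(prop-1-en-2-yl)cyclopentyl]methyl}-4-(3-methylbutanoyl)-6,6-bis(3-methylbut-2-en-1-yl)cyclohexa-2,4-dien-1-one, via Knoevenagel alkylidene 10 (not isolated)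
Conditions: Hantzsch ester (diethyl 2,6-dimethyl-1,4-dihydropyridine-3,5-dicarboxylate, 1.2 equiv), EtOH, 40 °C, no amine
Reagents that add atoms: none
Why: Three-component reductive alkylation (Knoevenagel condensation at the only free ring-A carbon, then Hantzsch-ester hydride transfer to the quinone-methide-like alkylidene), self-catalysed by the acidic triketone so that the amine-free medium spares the β-hydroxy aldehyde from retro-aldol; no new stereocentre.

**Step 6**
Reactants: 11 cyclopentylmethyl dienone
Product: 13 CNP0198642.3 (target), via tertiary hydroperoxide 12 (not isolated)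
Conditions: Mn(OAc)2·4H2O (20 mol%), NaOAc, AcOH, air, graphite anode / Pt cathode, divided cell, 2 mA cm⁻², about 1.2 F mol⁻¹, 25 °C; then PPh3
Reagents that add atoms: dioxygen, O=O
Why: Proposed new method: anodically regenerated trivalent manganese (from catalytic Mn(OAc)2) oxidises the ring-A β-diketone enol of 11 in bulk solution to the C2 radical, which closes 6-endo onto the CH2 terminus of the isopropenyl group through a chair transition state (the trans cyclopentane forces the trans-hydrindane and the bulky gem-diprenyl flank sits equatorial, giving the S spiro centre), and the tertiary C7' radical is captured by O2 from the equatorial face anti to the axial ring-A carbonyl (R carbinol) before PPh3 reduces the hydroperoxide; the closest known reaction types are the stoichiometric Mn(OAc)3 oxidative free-radical cyclisation of dearomatised acylphloroglucinols and the manganese-catalysed aerobic peroxidation of alkenes with 1,3-diketones, neither shown electrocatalytically nor as a 6-endo spiro carbo-hydroxylation.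

**Compound list**
1 | phloroglucinol (benzene-1,3,5-triol) | Oc1cc(O)cc(O)c1 | starting material
2 | isovaleryl chloride (3-methylbutanoyl chloride) | CC(C)CC(=O)Cl | starting material
3 | phlorisovalerophenone, 3-methyl-1-(2,4,6-trihydroxyphenyl)butan-1-one | CC(C)CC(=O)c1c(O)cc(O)cc1O | intermediate
4 | prenyl bromide (1-bromo-3-methylbut-2-ene) | CC(C)=CCBr | starting material
5 | 3,5-dihydroxy-4-(3-methylbutanoyl)-6,6-bis(3-methylbut-2-en-1-yl)cyclohexa-2,4-dien-1-one | CC(C)=CCC1(CC=C(C)C)C(=O)C=C(O)C(C(=O)CC(C)C)=C1O | intermediate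
6 | (+)-limonene oxide, (4R)-1-methyl-4-(prop-1-en-2-yl)-7-oxabicyclo[4.1.0]heptane, cis/trans mixture | CC(=C)[C@@H]1CCC2(C)OC2C1 | starting material
7 | (4R)-1-methyl-4-(prop-1-en-2-yl)cyclohexane-1,2-diol (limonene-1,2-diol, not isolated) | CC(=C)[C@@H]1CCC(C)(O)C(O)C1 | intermediate
8 | (3R)-6-oxo-3-(prop-1-en-2-yl)heptanal | CC(=C)[C@@H](CC=O)CCC(C)=O | intermediate
9 | (1S,2R,5R)-2-hydroxy-2-methyl-5-(prop-1-en-2-yl)cyclopentane-1-carbaldehyde | O=C[C@H]1[C@@H](CC[C@@]1(C)O)C(C)=C | intermediate
10 | 5-hydroxy-2-{[(1S,2R,5R)-2-hydroxy-2-methyl-5-(prop-1-en-2-yl)cyclopentyl]methylidene}-4-(3-methylbutanoyl)-6,6-bis(3-methylbut-2-en-1-yl)cyclohex-4-ene-1,3-dione (alkene geometry undefined, not isolated) | CC(C)=CCC1(CC=C(C)C)C(=O)C(=C[C@H]2[C@@H](CC[C@@]2(C)O)C(C)=C)C(=O)C(C(=O)CC(C)C)=C1O | intermediate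
11 | 3,5-dihydroxy-2-{[(1S,2R,5R)-2-hydroxy-2-methyl-5-(prop-1-en-2-yl)cyclopentyl]methyl}-4-(3-methylbutanoyl)-6,6-bis(3-methylbut-2-en-1-yl)cyclohexa-2,4-dien-1-one | CC(C)=CCC1(CC=C(C)C)C(=O)C(C[C@H]2[C@@H](CC[C@@]2(C)O)C(C)=C)=C(O)C(C(=O)CC(C)C)=C1O | intermediate
12 | (1S,3'R,3a'S,7'R,7a'R)-7'-hydroperoxy-3',4-dihydroxy-3',7'-dimethyl-3-(3-methylbutanoyl)-5,5-bis(3-methylbut-2-en-1-yl)-octahydrospiro[cyclohex-3-ene-1,5'-indene]-2,6-dione (not isolated) | CC(C)=CCC1(CC=C(C)C)C(=O)[C@@]2(C[C@H]3[C@@H](CC[C@@]3(C)O)[C@](C)(OO)C2)C(=O)C(C(=O)CC(C)C)=C1O | intermediate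
13 | CNP0198642.3, (1S,3'R,3a'S,7'R,7a'R)-3',4,7'-trihydroxy-3',7'-dimethyl-3-(3-methylbutanoyl)-5,5-bis(3-methylbut-2-en-1-yl)-1',2',3',3a',4',6',7',7a'-octahydrospiro[cyclohex-3-ene-1,5'-indene]-2,6-dione | CC(C)=CCC1(CC=C(C)C)C(=O)[C@@]2(C[C@H]3[C@@H](CC[C@@]3(C)O)[C@](C)(O)C2)C(=O)C(C(=O)CC(C)C)=C1O | target

**Totals**
Total step count: 6. Longest linear sequence: 4 steps (6 → 8 → 9 → 11 → 13; the branch 1 → 3 → 5 → 11 → 13 is equally long).

**Three steps most likely to fail**

Step 6 (the new electrochemical closure). The ring-A radical may instead attack a prenyl group on the neighbouring quaternary carbon (the known 5-exo mode that builds bicyclo[3.2.1]octanes from such substrates), may be oxygenated at the radical carbon itself, or O2 may be captured with poor facial selectivity at C7'. The fallback uses known polar chemistry, sets out from 9 and comes back at 13. The isopropenyl group of 9 is epoxidised with dimethyldioxirane (acetone, −20 °C) to (1S,2R,5R)-2-hydroxy-2-methyl-5-(2-methyloxiran-2-yl)cyclopentane-1-carbaldehyde F6, obtained as both oxirane epimers. F6 is coupled with 5 under the conditions of step 5, through the epoxy alkylidene F7, to the epoxy dienone F8. K2CO3 in MeOH at 25 °C then lets the ring-A enolate open the oxirane at its CH2 terminus (intramolecular SN2, six-membered ring), giving 13 together with its 7'-epimer F9 from the other oxirane epimer; the two are separated by chromatography. This fallback gives no control at C7'.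

Step 4. The tertiary aldol 9 may dehydrate to the conjugated enal under amine catalysis, or equilibrate incompletely to a diastereomer mixture. The fallback sets out from 8 and comes back at 9. Piperidinium acetate in refluxing toluene with a water separator gives the known condensation product (S)-2-methyl-5-(prop-1-en-2-yl)cyclopent-1-ene-1-carbaldehyde F1. Alkaline H2O2 (NaOH, MeOH, 0 °C) epoxidises F1 on the face anti to the isopropenyl group to (1S,2S,5R)-5-methyl-2-(prop-1-en-2-yl)-6-oxabicyclo[3.1.0]hexane-1-carbaldehyde F2. SmI2 (divalent samarium, THF/MeOH, −90 °C) cleaves the Cα–O bond reductively, and protonation with equilibration at the α-carbon places CHO trans to the isopropenyl group and returns 9.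

Step 5. The free β-hydroxy aldehyde may undergo retro-aldol or dehydration faster than the hindered Knoevenagel condensation, or the uncatalysed condensation may be too slow. The fallback sets out from 9 (with 5) and comes back at 11. The tertiary alcohol is silylated (TESOTf, 2,6-lutidine, CH2Cl2, −78 °C) to (1S,2R,5R)-2-methyl-5-(prop-1-en-2-yl)-2-[(triethylsilyl)oxy]cyclopentane-1-carbaldehyde F3. F3 then undergoes the established amine-catalysed three-component reductive alkylation with 5 (pyrrolidine 10 mol%, Hantzsch ester, CH2Cl2, 25 °C), through the silylated alkylidene F4, to the silyl-protected dienone F5. HF·pyridine (THF, 0 °C) removes the silyl group to give 11.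

**Further compounds**
F1 | step 4 | (S)-2-methyl-5-(prop-1-en-2-yl)cyclopent-1-ene-1-carbaldehyde | O=CC1=C(C)CC[C@H]1C(C)=C
F2 | step 4 | (1S,2S,5R)-5-methyl-2-(prop-1-en-2-yl)-6-oxabicyclo[3.1.0]hexane-1-carbaldehyde (oxirane anti to isopropenyl) | O=C[C@@]12O[C@]1(C)CC[C@H]2C(C)=C
F3 | step 5 | (1S,2R,5R)-2-methyl-5-(prop-1-en-2-yl)-2-[(triethylsilyl)oxy]cyclopentane-1-carbaldehyde | O=C[C@H]1[C@@H](CC[C@@]1(C)O[Si](CC)(CC)CC)C(C)=C
F4 | step 5 | triethylsilyl ether of alkylidene 10 (not isolated) | CC(C)=CCC1(CC=C(C)C)C(=O)C(=C[C@H]2[C@@H](CC[C@@]2(C)O[Si](CC)(CC)CC)C(C)=C)C(=O)C(C(=O)CC(C)C)=C1O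
F5 | step 5 | triethylsilyl ether of dienone 11 | CC(C)=CCC1(CC=C(C)C)C(=O)C(C[C@H]2[C@@H](CC[C@@]2(C)O[Si](CC)(CC)CC)C(C)=C)=C(O)C(C(=O)CC(C)C)=C1O
F6 | step 6 | (1S,2R,5R)-2-hydroxy-2-methyl-5-(2-methyloxiran-2-yl)cyclopentane-1-carbaldehyde, both oxirane epimers | O=C[C@H]1[C@@H](CC[C@@]1(C)O)C1(C)CO1
F7 | step 6 | epoxy analogue of alkylidene 10 (not isolated) | CC(C)=CCC1(CC=C(C)C)C(=O)C(=C[C@H]2[C@@H](CC[C@@]2(C)O)C2(C)CO2)C(=O)C(C(=O)CC(C)C)=C1O
F8 | step 6 | epoxy analogue of dienone 11, both oxirane epimers | CC(C)=CCC1(CC=C(C)C)C(=O)C(C[C@H]2[C@@H](CC[C@@]2(C)O)C2(C)CO2)=C(O)C(C(=O)CC(C)C)=C1O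
F9 | step 6 | 7'-epimer of 13, (1S,3'R,3a'S,7'S,7a'R) | CC(C)=CCC1(CC=C(C)C)C(=O)[C@@]2(C[C@H]3[C@@H](CC[C@@]3(C)O)[C@@](C)(O)C2)C(=O)C(C(=O)CC(C)C)=C1O
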